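How much of a 700 mM charge stands as target at 5.9 min? The shares already read climb with charge, but each share is what was made minus what may have been lost, so the question is how long target sits in the flask.

| flask | starting material | time |
|---|---|---|
| Sunday's | 200 mM |  |
| Friday's | 100 mM |  |
| Saturday's | 400 mM |  |
| Wednesday's | 700 mM | 5.9 min |

| Sunday's run: time / min | Sunday's run: [target] / mM | Friday's run: time / min | Friday's run: [target] / mM | Saturday's run: time / min | Saturday's run: [target] / mM |
|---|---|---|---|---|---|
| 0.24 | 6.3 | 0.24 | 4.5 | 0.24 | 13.1 |
| 0.45 | 10.2 | 0.45 | 4.3 | 0.45 | 21.2 |
| 0.86 | 20.4 | 0.86 | 9.8 | 0.86 | 49.5 |
| 1.6 | 40.8 | 1.6 | 17.0 | 1.6 | 107.3 |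
| 3.1 | 78.2 | 3.1 | 31.4 | 3.1 | 223.6 |
| 5.9 | 117.6 | 5.9 | 46.4 | 5.9 | 283.3 |

(readings scatter by 1 mM)

- apparent order in [starting material] of the starting rate, round the charge of the Sunday's run (the rate where two percent of its starting material have turned into target) (one fixed amount of target, the same in the runs compared)
- target in the Wednesday's run at 5.9 min, as a share of the starting material charged

- Overall: starting material -> target.
- Constant volume, constant temperature.
- An order is taken over about fifteen percent of the charge, up and down.

The first question is how fast the charge turns. Read between neighbouring points, half of Sunday's charge is target at 4.65 min, and half of Saturday's at 2.80 min, which is sooner, as autocatalysis gives. The same shrinkage per doubling puts Wednesday's half-way point at 1.85 min.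

My next question is how long target waits. Call the exposure time the minutes from the half-way point to the reading: 3.10 min in Saturday's flask, and 4.05 min in Wednesday's.

If Saturday's charge has all turned, its share of 70.8% reads as a first-order loss of 0.111 min⁻¹. Over Wednesday's longer exposure, that leaves 63.8%, my own figure, and it reads low if Saturday's flask still held starting material.

The forecast says 85%, with order 1.05, from a trend in share and an integrated estimate that, in its words, “misses Saturday's sharp stall”.

The flask gives 70.7% and order 1.0.

    starting material → target (0.1122 min⁻¹)
    starting material + target → 2 target (1.980 L mol⁻¹ min⁻¹)
    target → decomposed product (0.08700 min⁻¹)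

Wednesday's share falls short through the conversion of target into decomposed product: without that step the same flask gives 99.8%, a difference of 29 percentage points. Applying the loss constant of 0.0870 min⁻¹ over the exposure time of 4.05 min to that figure gives an estimate of 70.2% for Wednesday's share, against the flask's 70.7%.

Readings and results come from a simulation for substances that don't exist; the scatter is artificial.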